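Take the ratio of the first-portion decay constants of starting material, Sunday's over Thursday's: it reads 1.83 for twice the reagent. So treat the decay as pseudo-first-order, with the constant proportional to [reagent].

common to all: starting material 0.050 M (in portions, 4)

|  | reagent | remark | time |
|---|---|---|---|
| Thursday's | 0.10 M | the very flask that is asked about, followed so far; portions every 50 min |  |
| Sunday's | 0.20 M | run made earlier; portions every 50 min |  |
| flask | 0.100 M | the portions of starting material follow each other after 50 min, the first at the start | 3.0 h |

| run | time / min | target / % | over-reaction product B / % | intermediate B / % | starting material / % | side product / % | intermediate A / % |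
|---|---|---|---|---|---|---|---|
| Thursday's | 2.00 | 0 | 0.8 | 0 | 24.9 | 0 | 1.0 |
| Thursday's | 6.00 | 0 | 0 | 1.3 | 23.7 | 0.3 | 2.1 |
| Thursday's | 10.0 | 2.1 | 0 | 0 | 22.0 | 0 | 0.6 |
| Thursday's | 15.0 | 2.4 | 2.5 | 0.7 | 20.7 | 0 | 2.0 |
| Thursday's | 20.0 | 0.9 | 2.0 | 0 | 18.9 | 0 | 3.3 |
| Thursday's | 30.0 | 3.0 | 1.8 | 0 | 19.2 | 1.0 | 1.9 |
| Thursday's | 40.0 | 2.6 | 2.0 | 0.9 | 15.0 | 0.2 | 4.1 |
| Sunday's | 10.0 | 2.1 | 0.9 | 0 | 19.9 | 0 | 1.1 |
| Sunday's | 15.0 | 3.5 | 0.3 | 0.2 | 18.2 | 0 | 2.1 |
| Sunday's | 25.0 | 5.4 | 3.1 | 1.3 | 14.8 | 1.2 | 3.6 |
| Sunday's | 40.0 | 6.1 | 4.5 | 1.0 | 12.2 | 1.6 | 0.8 |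
| Sunday's | 50.0 | 7.1 | 7.6 | 0 | 7.5 | 0.2 | 1.6 |
| Sunday's | 80.0 | 11.7 | 17.6 | 1.8 | 18.9 | 0 | 3.1 |
| Sunday's | 120 | 12.5 | 29.7 | 1.3 | 27.0 | 0.6 | 4.5 |

(scatter of a reading: 1 percentage point)

* the species that holds most of what was charged as starting material, at 3.0 h (intermediate B / starting material / side product / over-reaction product B / target / intermediate A)
* the largest share itself, whichever of these holds it, in percent of the starting material charged

- a reading at the moment of an addition is taken just before it
- percentages count the whole charge, also what has not yet gone in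

But portions arrive at different times, so replace them by one lot of their mean age. At 120 min on Sunday, 3 portions are in, their mean age is 70.0 min, and 27.0% stands of 75.0% added. Call the logarithm of added over left, divided by mean age, the whole-run mean constant: 0.0146 min⁻¹, a reading that is lower than the first-portion value.

Scale it to Thursday's flask: 0.00730 min⁻¹. At 3.0 h the mean age is 105 min, so my reckoning leaves 46.5%. Give over-reaction product B its Sunday share of what reacted: 33.1%, less than the starting material.

The forecast names starting material at 50%, range 43% to 57%, higher than mine: “so starting material holds the most”.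

Thursday's flask gives starting material at 45.0%, with over-reaction product B at 31.9%. In Thursday's flask the last portion has stood 0.500 h by then, less than the 1.1 h half-life of starting material by its forward step into intermediate A, way back not counted and other concentrations as charged. Just before that portion went in, at 2.50 h, starting material stood at 32.1%. With the time and the other charges held, over-reaction product B draws level with starting material at 0.126 M of reagent.

    intermediate B → side product (k = 0.00210 min⁻¹)
    2 starting material → homo dimer (k = 0.0360 M⁻¹ min⁻¹)
    target → over-reaction product A (k = 1.40 × 10⁻⁵ min⁻¹)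
    reagent + intermediate A → target (k = 0.880 M⁻¹ min⁻¹)
    intermediate A ⇌ intermediate B (K = 0.410, k = 0.0170 min⁻¹)
    target → over-reaction product B (k = 0.0330 min⁻¹)
    starting material + reagent ⇌ intermediate A (K = 17.0 M⁻¹, k = 0.110 M⁻¹ min⁻¹)

For the neighbour at 0.40 M of reagent, the mean constant leaves 4.67% starting material. That neighbour gives 10.3%, and over-reaction product B holds 70.8%.

Readings and results come from a simulation for substances that don't exist; the scatter is artificial.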